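**Retrosynthetic overview**

1. Numbering as in eremophilane: ring A = C1–C5 and C10 (C2 ketone; methyl groups on C4 and C5), ring B = C5–C10 (isopropenyl on C7, esters on C8 and C9). The two esters go on last, onto diol-ketone 17 (C8 tiglate first, C9 senecioate second).
2. The C7 isopropenyl group comes from a C7 boronic ester (Zweifel olefination, retention) made by hydroboration of a C6=C7 alkene anti to the C8 oxygen; that alkene is what remains of a temporary C6 ketone (enol triflate, formate reduction).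
3. Key disconnection of C3–C4 together with C5–C10: ring A is a cyclohexanone whose C2 carbonyl stands 1,4 to the quaternary C5 and whose cis-dimethylated C4–C5 edge lies between C3 and C10. This is the retron of a Diels–Alder reaction of a 2-oxygenated diene (C10=C1–C2(OEt)=C3) with an (E)-tigloyl C4=C5 dienophile; the four carbons C6–C9 of ring B are the tether and a temporary C6 ketone activates the dienophile.
4. The acyclic triene 6 is assembled from 2-deoxy-L-ribose (C6–C10, with C8 and C9 as a cis-acetonide), (E)-2-bromobut-2-ene (C4, C5 and both methyl groups), iodoform (C1) and tributyl(1-ethoxyvinyl)stannane (C2, C3).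
5. Ring order: rings A and B are formed together in the one intramolecular Diels–Alder step (ring A by the cycloaddition, ring B by the tether through the new C5–C10 bond); no other ring-forming step is needed.

Key step: step 6

Remark: β means the face of the decalin that carries the C5 methyl group; 2-deoxy-L-ribose is taken as the commercial source of C8 and C9, and 3 is carried as a mixture at C6 because that centre becomes a ketone in step 3.

**Route**

Step 1
Reactants: 1 2-deoxy-L-ribose
Product: 2 2-deoxy-3,4-O-isopropylidene-L-erythro-pentopyranose (anomeric mixture)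
Conditions: 2-methoxypropene, PPTS (cat.), EtOAc, 0 → 25 °C
Reagents that add atoms: 2-methoxypropene, COC(C)=C
Why: Acid-catalysed acetonide formation on the cis-3,4-diol of the pyranose form should leave the lactol free for step 2; no stereocentre is made.

Step 2
Reactants: 2 2-deoxy-3,4-O-isopropylidene-L-erythro-pentopyranose
Product: 3 (3E)-1-[(4R,5S)-5-(hydroxymethyl)-2,2-dimethyl-1,3-dioxolan-4-yl]-3-methylpent-3-en-2-ol (mixture at the carbinol carbon)
Conditions: (E)-2-bromobut-2-ene, t-BuLi, Et2O, −78 °C; add 2 in THF, −78 → 0 °C; H2O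
Reagents that add atoms: (E)-2-bromobut-2-ene, C/C=C(\C)Br
Why: Lithium–bromine exchange with retention of alkene geometry and 1,2-addition of the alkenyllithium to the aldehyde form of the lactol should give the diol; the new C6 carbinol centre is not controlled and need not be, since step 3 oxidises it.

Step 3
Reactants: 3 (3E)-1-[(4R,5S)-5-(hydroxymethyl)-2,2-dimethyl-1,3-dioxolan-4-yl]-3-methylpent-3-en-2-ol
Product: 4 (4R,5R)-2,2-dimethyl-5-[(3E)-3-methyl-2-oxopent-3-en-1-yl]-1,3-dioxolane-4-carbaldehyde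
Conditions: (COCl)2, DMSO, CH2Cl2, −78 °C; i-Pr2NEt, −78 → −30 °C; used crude
Reagents that add atoms: none
Why: Swern oxidation activates both hydroxyl groups before the base is added, so no lactol can form between the new aldehyde and the C6 hydroxyl, and the low temperature should protect the epimerisable C9 centre next to the aldehyde.

Step 4
Reactants: 4 (4R,5R)-2,2-dimethyl-5-[(3E)-3-methyl-2-oxopent-3-en-1-yl]-1,3-dioxolane-4-carbaldehyde
Product: 5 (3E)-1-[(4R,5S)-5-[(E)-2-iodoethenyl]-2,2-dimethyl-1,3-dioxolan-4-yl]-3-methylpent-3-en-2-one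
Conditions: CrCl2 (6 equiv), CHI3 (2 equiv), THF, 0 → 25 °C
Reagents that add atoms: iodoform, IC(I)I
Why: Takai olefination: the geminal dichromium species from iodoform should add to the aldehyde only (the ketone is far slower) and give the (E)-iodoalkene.

Step 5
Reactants: 5 (3E)-1-[(4R,5S)-5-[(E)-2-iodoethenyl]-2,2-dimethyl-1,3-dioxolan-4-yl]-3-methylpent-3-en-2-one
Product: 6 (3E)-1-[(4R,5S)-5-[(1E)-3-ethoxybuta-1,3-dien-1-yl]-2,2-dimethyl-1,3-dioxolan-4-yl]-3-methylpent-3-en-2-one
Conditions: tributyl(1-ethoxyvinyl)stannane, Pd(PPh3)4 (5 mol %), CuI (10 mol %), DMF, 25 → 40 °C; chromatography on Et3N-treated silica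
Reagents that add atoms: tributyl(1-ethoxyvinyl)stannane, CCOC(=C)[Sn](CCCC)(CCCC)CCCC
Why: Stille cross-coupling with retention of the (E)-iodoalkene geometry should give the 2-ethoxy-1,3-diene under neutral conditions that spare the enolisable β-alkoxy ketone.

Step 6
Reactants: 6 (3E)-1-[(4R,5S)-5-[(1E)-3-ethoxybuta-1,3-dien-1-yl]-2,2-dimethyl-1,3-dioxolan-4-yl]-3-methylpent-3-en-2-one
Product: 7 cis-fused adduct 2-ethoxy-8α,9α-(isopropylidenedioxy)-4β,5β-dimethyl-10βH-decal-1-en-6-one (eremophilane numbering)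
Conditions: toluene (0.01 M), BHT (cat.), 150 °C, sealed tube
Reagents that add atoms: none
Why: Thermal intramolecular Diels–Alder reaction (closest known type: cyclisation of 1,7,9-decatrien-3-ones that carry a 2-oxygenated diene): C3 is the nucleophilic terminus of the 2-ethoxydiene and C4 the β-carbon of the tigloyl enone, so the electronically matched, asynchronous [4+2] forms C3–C4 in the lead and C5–C10 with it. Ring A is closed as the cyclohexene of the cycloaddition (C10, C1, C2, C3 from the diene; C4, C5 from the dienophile) and ring B as the fused six-membered carbocycle of the four-atom tether C6–C9. The (E)-tigloyl geometry is transferred suprafacially and puts the C4 and C5 methyl groups cis; the (E)-diene with the tether carbonyl C6 endo (under the diene) gives the cis ring fusion, H10 cis to the C5 methyl. The absolute sense comes from the cis-dioxolane on C8/C9: in the chair-like endo tether the C9–O bond should be pseudo-equatorial, because the alternative places it 1,3-diaxial to the C5 methyl of the dienophile, so the dioxolane ends on the face opposite to H10 and the two methyl groups. The step needs endo over exo selectivity (cis over trans fusion) and π-facial selectivity; the in-chain carbonyl is expected to secure the first and the sugar-derived acetonide the second. No Lewis acid is used, so the β-alkoxy ketone and the acid-labile enol ethers should survive.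

Step 7
Reactants: 7 2-ethoxy-8α,9α-(isopropylidenedioxy)-4β,5β-dimethyl-10βH-decal-1-en-6-one
Product: 8 2,2-(ethylenedioxy)-8α,9α-(isopropylidenedioxy)-4β,5β-dimethyl-10βH-decalin-6-one
Conditions: ethylene glycol, PPTS (cat.), benzene, 25 °C
Reagents that add atoms: ethylene glycol, OCCO
Why: Acid-catalysed addition of the diol to the enol ether and transacetalisation should give the dioxolane under conditions that leave the hindered C6 ketone (next to the quaternary C5) and the acetonide untouched.

Step 8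
Reactants: 8 2,2-(ethylenedioxy)-8α,9α-(isopropylidenedioxy)-4β,5β-dimethyl-10βH-decalin-6-one
Product: 10 2,2-(ethylenedioxy)-8α,9α-(isopropylidenedioxy)-4β,5β-dimethyl-10βH-decal-6-en-6-yl trifluoromethanesulfonate, via potassium enolate 9 (not isolated)
Conditions: KN(SiMe3)2, THF, −78 °C; PhNTf2, −78 → −40 °C
Reagents that add atoms: N-phenylbis(trifluoromethanesulfonimide), O=S(=O)(N(c1ccccc1)S(=O)(=O)C(F)(F)F)C(F)(F)F
Why: Regiospecific enolisation (C7 is the only α-position with hydrogen, C5 being quaternary) and O-triflation of the potassium enolate at −78 °C should outrun β-elimination of the C8 oxygen.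

Step 9
Reactants: 10 2,2-(ethylenedioxy)-8α,9α-(isopropylidenedioxy)-4β,5β-dimethyl-10βH-decal-6-en-6-yl trifluoromethanesulfonate
Product: 11 2,2-(ethylenedioxy)-8α,9α-(isopropylidenedioxy)-4β,5β-dimethyl-10βH-decal-6-ene
Conditions: Pd(OAc)2 (5 mol %), PPh3 (10 mol %), HCO2H, n-Bu3N, DMF, 60 °C
Reagents that add atoms: none
Why: Palladium-catalysed formate reduction of an enol triflate (oxidative addition, decarboxylation of formate to a palladium hydride, reductive elimination) should replace OTf by H, which completes removal of the temporary C6 oxygen without touching the acetals.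

Step 10
Reactants: 11 2,2-(ethylenedioxy)-8α,9α-(isopropylidenedioxy)-4β,5β-dimethyl-10βH-decal-6-ene
Product: 13 2,2-(ethylenedioxy)-8α,9α-(isopropylidenedioxy)-4β,5β-dimethyl-7β-(4,4,5,5-tetramethyl-1,3,2-dioxaborolan-2-yl)-10βH-decalin, via monoalkylborane 12 (not isolated)
Conditions: BH3·THF (3 equiv), THF, 0 → 25 °C; then pinacol, 25 °C
Reagents that add atoms: borane–tetrahydrofuran, [BH3-][O+]1CCCC1; pinacol, CC(C)(O)C(C)(C)O
Why: Hydroboration (syn four-centre addition) should place boron on C7, away from the quaternary C5 and next to the electron-withdrawing allylic C8–O bond, and on the β face anti to the dioxolane, which sets C7; pinacol then converts the monoalkylborane into the boronic ester with loss of H2.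

Step 11
Reactants: 13 2,2-(ethylenedioxy)-8α,9α-(isopropylidenedioxy)-4β,5β-dimethyl-7β-(4,4,5,5-tetramethyl-1,3,2-dioxaborolan-2-yl)-10βH-decalin
Product: 16 2,2-(ethylenedioxy)-7β-isopropenyl-8α,9α-(isopropylidenedioxy)-4β,5β-dimethyl-10βH-decalin, via lithium boronate complex 14 (not isolated), via iodo boronic ester 15 (not isolated)
Conditions: 2-bromopropene, t-BuLi, THF, −78 °C; add 13, −78 → 0 °C; I2, MeOH/THF, −78 °C; NaOMe, MeOH, −78 → 25 °C
Reagents that add atoms: 2-bromopropene, CC(Br)=C
Why: Zweifel olefination: the isopropenyl boronate complex should undergo iodine-triggered, stereoretentive 1,2-migration of C7 from boron to carbon and methoxide-induced anti elimination of the β-iodo boronic ester, so the C7 configuration set in step 10 is kept.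

Step 12
Reactants: 16 2,2-(ethylenedioxy)-7β-isopropenyl-8α,9α-(isopropylidenedioxy)-4β,5β-dimethyl-10βH-decalin
Product: 17 8α,9α-dihydroxy-7β-isopropenyl-4β,5β-dimethyl-10βH-decalin-2-one (8α,9α-dihydroxy-10βH-eremophil-11-en-2-one)
Conditions: HCl (2 M aq.)/THF 1:4, 25 °C
Reagents that add atoms: water, O
Why: Acid-catalysed acetal hydrolysis should remove both the acetonide and the dioxolane; no stereocentre is α to the liberated ketone, so none can epimerise.

Step 13
Reactants: 17 8α,9α-dihydroxy-7β-isopropenyl-4β,5β-dimethyl-10βH-decalin-2-one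
Product: 18 9α-hydroxy-8α-tigloyloxy-10βH-eremophil-11-en-2-one
Conditions: (E)-2-methylbut-2-enoyl chloride (1.1 equiv), pyridine, DMAP (cat.), CH2Cl2, −20 °C
Reagents that add atoms: (E)-2-methylbut-2-enoyl chloride (tigloyl chloride), C/C=C(\C)C(=O)Cl
Why: DMAP-catalysed acylation at low temperature should pick the equatorial C8 hydroxyl, because in the ring B chair with equatorial isopropenyl the C9 hydroxyl is axial and 1,3-diaxial to the C4–C5 bond.

Step 14
Reactants: 18 9α-hydroxy-8α-tigloyloxy-10βH-eremophil-11-en-2-one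
Product: 19 (4S,5R,7R,8R,9S,10S)-9-senecioyloxy-8-tigloyloxyeremophil-11-en-2-one (9α-senecioyloxy-8α-tigloyloxy-10βH-eremophil-11-en-2-one)
Conditions: 3-methylbut-2-enoyl chloride (3 equiv), pyridine, DMAP, CH2Cl2, 25 → 40 °C
Reagents that add atoms: 3-methylbut-2-enoyl chloride (senecioyl chloride), CC(C)=CC(=O)Cl
Why: Forced DMAP-catalysed acylation of the remaining axial C9 hydroxyl should complete the target; pyridine is used instead of a trialkylamine so that the acid chloride is not deconjugated through a vinylketene.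

**Compound list**

1 | 2-deoxy-L-ribose, (3R,4S)-3,4,5-trihydroxypentanal | O=CC[C@@H](O)[C@@H](O)CO | starting material
2 | 2-deoxy-3,4-O-isopropylidene-L-erythro-pentopyranose (anomeric mixture) | OC1C[C@H]2OC(C)(C)O[C@H]2CO1 | intermediate
3 | (3E)-1-[(4R,5S)-5-(hydroxymethyl)-2,2-dimethyl-1,3-dioxolan-4-yl]-3-methylpent-3-en-2-ol (mixture at the carbinol carbon) | C/C=C(\C)C(O)C[C@H]1OC(C)(C)O[C@H]1CO | intermediate
4 | (4R,5R)-2,2-dimethyl-5-[(3E)-3-methyl-2-oxopent-3-en-1-yl]-1,3-dioxolane-4-carbaldehyde | C/C=C(\C)C(=O)C[C@H]1OC(C)(C)O[C@H]1C=O | intermediate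
5 | (3E)-1-[(4R,5S)-5-[(E)-2-iodoethenyl]-2,2-dimethyl-1,3-dioxolan-4-yl]-3-methylpent-3-en-2-one | C/C=C(\C)C(=O)C[C@H]1OC(C)(C)O[C@H]1/C=C/I | intermediate
6 | (3E)-1-[(4R,5S)-5-[(1E)-3-ethoxybuta-1,3-dien-1-yl]-2,2-dimethyl-1,3-dioxolan-4-yl]-3-methylpent-3-en-2-one | C/C=C(\C)C(=O)C[C@H]1OC(C)(C)O[C@H]1/C=C/C(OCC)=C | intermediate
7 | 2-ethoxy-8α,9α-(isopropylidenedioxy)-4β,5β-dimethyl-10βH-decal-1-en-6-one (cis-fused) | C1C(=O)[C@@]2(C)[C@H](C=C(OCC)C[C@@H]2C)[C@H](OC(C)(C)O3)[C@@H]13 | intermediate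
8 | 2,2-(ethylenedioxy)-8α,9α-(isopropylidenedioxy)-4β,5β-dimethyl-10βH-decalin-6-one | C1C(=O)[C@@]2(C)[C@H](CC4(OCCO4)C[C@@H]2C)[C@H](OC(C)(C)O3)[C@@H]13 | intermediate
9 | potassium C6 enolate of 8 (C6=C7) | C1=C([O-])[C@@]2(C)[C@H](CC4(OCCO4)C[C@@H]2C)[C@H](OC(C)(C)O3)[C@@H]13.[K+] | intermediate
10 | 2,2-(ethylenedioxy)-8α,9α-(isopropylidenedioxy)-4β,5β-dimethyl-10βH-decal-6-en-6-yl trifluoromethanesulfonate | C1=C(OS(=O)(=O)C(F)(F)F)[C@@]2(C)[C@H](CC4(OCCO4)C[C@@H]2C)[C@H](OC(C)(C)O3)[C@@H]13 | intermediate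
11 | 2,2-(ethylenedioxy)-8α,9α-(isopropylidenedioxy)-4β,5β-dimethyl-10βH-decal-6-ene | C1=C[C@@]2(C)[C@H](CC4(OCCO4)C[C@@H]2C)[C@H](OC(C)(C)O3)[C@@H]13 | intermediate
12 | 7β-boranyl (BH2) derivative of the decalin bis-acetal | [BH2][C@H]5C[C@@]2(C)[C@H](CC4(OCCO4)C[C@@H]2C)[C@H](OC(C)(C)O3)[C@@H]53 | intermediate
13 | 2,2-(ethylenedioxy)-8α,9α-(isopropylidenedioxy)-4β,5β-dimethyl-7β-(4,4,5,5-tetramethyl-1,3,2-dioxaborolan-2-yl)-10βH-decalin | CC1(C)OB(OC1(C)C)[C@H]5C[C@@]2(C)[C@H](CC4(OCCO4)C[C@@H]2C)[C@H](OC(C)(C)O3)[C@@H]53 | intermediate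
14 | lithium isopropenyl boronate complex of 13 | [Li+].C=C(C)[B-]1(OC(C)(C)C(C)(C)O1)[C@H]5C[C@@]2(C)[C@H](CC4(OCCO4)C[C@@H]2C)[C@H](OC(C)(C)O3)[C@@H]53 | intermediate
15 | β-iodo boronic ester after 1,2-migration (C7 bonded to the carbon that carries CH3, CH2I and the boronic ester; mixture at that carbon) | ICC(C)(B1OC(C)(C)C(C)(C)O1)[C@H]5C[C@@]2(C)[C@H](CC4(OCCO4)C[C@@H]2C)[C@H](OC(C)(C)O3)[C@@H]53 | intermediate
16 | 2,2-(ethylenedioxy)-7β-isopropenyl-8α,9α-(isopropylidenedioxy)-4β,5β-dimethyl-10βH-decalin | C=C(C)[C@H]1C[C@@]2(C)[C@H](CC4(OCCO4)C[C@@H]2C)[C@H](OC(C)(C)O3)[C@@H]13 | intermediate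
17 | 8α,9α-dihydroxy-10βH-eremophil-11-en-2-one | C=C(C)[C@H]1C[C@@]2(C)[C@H](CC(=O)C[C@@H]2C)[C@H](O)[C@@H]1O | intermediate
18 | 9α-hydroxy-8α-tigloyloxy-10βH-eremophil-11-en-2-one | C=C(C)[C@H]1C[C@@]2(C)[C@H](CC(=O)C[C@@H]2C)[C@H](O)[C@@H]1OC(=O)/C(C)=C/C | intermediate
19 | (4S,5R,7R,8R,9S,10S)-9-senecioyloxy-8-tigloyloxyeremophil-11-en-2-one | C=C(C)[C@H]1C[C@@]2(C)[C@H](CC(=O)C[C@@H]2C)[C@H](OC(=O)C=C(C)C)[C@@H]1OC(=O)/C(C)=C/C | target

**Step count and risks**

Total step count: 14. Longest linear sequence: 14 steps (from 1).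

Steps most likely to fail:

Step 6. The cyclisation may run partly through the exo transition state (trans ring fusion) or on the other diene face (dioxolane syn to the C5 methyl), and at the temperature needed the β-alkoxy ketone may eliminate. The fallback sets out from 4 and returns at 8. Wittig olefination of 4 with 1-(triphenylphosphoranylidene)propan-2-one (CH2Cl2, 25 °C) gives the bis-enone F1. Pyrrolidine (1.2 equiv, 4 Å molecular sieves, toluene, 25 °C, then aqueous AcOH) turns the methyl enone into its cross-conjugated 2-aminodiene, which should close rings A and B at ambient temperature by a stepwise Michael–Michael (enamine) sequence and hydrolyse to the diketone F2. Ethylene glycol/PPTS then ketalises only the unhindered C2 ketone and gives 8.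

Step 10. Boron may add at C6 or from the α face, and the C7 borane may lose the C8 oxygen by β-elimination. The fallback sets out from 8 and returns at 16. LiN(i-Pr)2 (THF, −78 °C), acetone, then Me3SiCl gives the aldol silyl ether F3; acetone should add to the C7 enolate anti to the dioxolane. i-Bu2AlH (CH2Cl2, −78 °C) gives the C6 alcohol F4. NaH, CS2, MeI (THF) gives the xanthate F5. Bu3SnH, AIBN (toluene, 90 °C, Barton–McCombie deoxygenation) gives the deoxygenated silyl ether F6. n-Bu4NF (THF) gives the tertiary alcohol F7, and Burgess reagent (benzene, 50 °C) dehydrates it towards the methyl group to give 16.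

Step 13. The acid chloride may discriminate poorly between the two hydroxyl groups, or the tigloyl group may migrate from O8 to O9 during the forcing acylation of step 14. The fallback sets out from 17 and returns at 19. Et3SiCl, imidazole (DMF, −20 °C) silylates the equatorial C8 hydroxyl with a bulkier and more selective electrophile and gives the silyl ether F8. 3-Methylbut-2-enoyl chloride, pyridine, DMAP then acylates C9 with no neighbouring ester present and gives the senecioate F9. HF·pyridine (THF, 0 °C) gives the hydroxy ester F10, and (E)-2-methylbut-2-enoyl chloride, pyridine, DMAP (−20 °C) acylates the unhindered C8 hydroxyl to give 19.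

Further compounds
F1 | step 6 | (3E)-1-[(4R,5S)-2,2-dimethyl-5-[(1E)-3-oxobut-1-en-1-yl]-1,3-dioxolan-4-yl]-3-methylpent-3-en-2-one | C/C=C(\C)C(=O)C[C@H]1OC(C)(C)O[C@H]1/C=C/C(C)=O
F2 | step 6 | 8α,9α-(isopropylidenedioxy)-4β,5β-dimethyl-10βH-decalin-2,6-dione | C1C(=O)[C@@]2(C)[C@H](CC(=O)C[C@@H]2C)[C@H](OC(C)(C)O3)[C@@H]13
F3 | step 10 | 2,2-(ethylenedioxy)-8α,9α-(isopropylidenedioxy)-4β,5β-dimethyl-7β-[2-(trimethylsilyloxy)propan-2-yl]-10βH-decalin-6-one | C[Si](C)(C)OC(C)(C)[C@H]1C(=O)[C@@]2(C)[C@H](CC4(OCCO4)C[C@@H]2C)[C@H](OC(C)(C)O3)[C@@H]13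
F4 | step 10 | corresponding C6 alcohol (mixture at C6) | C[Si](C)(C)OC(C)(C)[C@H]1C(O)[C@@]2(C)[C@H](CC4(OCCO4)C[C@@H]2C)[C@H](OC(C)(C)O3)[C@@H]13
F5 | step 10 | corresponding C6 O-alkyl S-methyl xanthate | C[Si](C)(C)OC(C)(C)[C@H]1C(OC(=S)SC)[C@@]2(C)[C@H](CC4(OCCO4)C[C@@H]2C)[C@H](OC(C)(C)O3)[C@@H]13
F6 | step 10 | 2,2-(ethylenedioxy)-8α,9α-(isopropylidenedioxy)-4β,5β-dimethyl-7β-[2-(trimethylsilyloxy)propan-2-yl]-10βH-decalin | C[Si](C)(C)OC(C)(C)[C@H]1C[C@@]2(C)[C@H](CC4(OCCO4)C[C@@H]2C)[C@H](OC(C)(C)O3)[C@@H]13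
F7 | step 10 | 2,2-(ethylenedioxy)-7β-(2-hydroxypropan-2-yl)-8α,9α-(isopropylidenedioxy)-4β,5β-dimethyl-10βH-decalin | CC(C)(O)[C@H]1C[C@@]2(C)[C@H](CC4(OCCO4)C[C@@H]2C)[C@H](OC(C)(C)O3)[C@@H]13
F8 | step 13 | 9α-hydroxy-8α-(triethylsilyloxy)-10βH-eremophil-11-en-2-one | C=C(C)[C@H]1C[C@@]2(C)[C@H](CC(=O)C[C@@H]2C)[C@H](O)[C@@H]1O[Si](CC)(CC)CC
F9 | step 13 | 9α-senecioyloxy-8α-(triethylsilyloxy)-10βH-eremophil-11-en-2-one | C=C(C)[C@H]1C[C@@]2(C)[C@H](CC(=O)C[C@@H]2C)[C@H](OC(=O)C=C(C)C)[C@@H]1O[Si](CC)(CC)CC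
F10 | step 13 | 8α-hydroxy-9α-senecioyloxy-10βH-eremophil-11-en-2-one | C=C(C)[C@H]1C[C@@]2(C)[C@H](CC(=O)C[C@@H]2C)[C@H](OC(=O)C=C(C)C)[C@@H]1O
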